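Abbreviations: TBS = tert-butyldimethylsilyl, TES = triethylsilyl, Piv = pivaloyl. Atom labels C1–C8a follow isochromene numbering of the target throughout, also for open-chain intermediates.

## Structural features

The target is a 6,7-dihydro-1H-isochromen-8(5H)-one: carbocyclic ring A (C4a, C5, C6, C7, C8, C8a) is fused through the C4a=C8a double bond to the 2H-pyran ring B (C1, O2, C3, C4, C4a, C8a). The C8 ketone, the tetrasubstituted C4a=C8a alkene and the C3=C4 enol ether form one cross-conjugated push–pull system, a doubly vinylogous ester that ends at O2. C3 carries a trans epoxide, (2S,3R)-3-methyloxiran-2-yl, whose two adjacent stereocentres lie next to the enol ether, so the unit is a vinyl epoxide. Ring A holds the other two stereocentres, also adjacent: C6 (R, secondary, esterified by orsellinic acid) and C7 (R, tertiary carbinol bearing methyl, alpha to the ketone), with the two oxygens cis. Fragile groups are the vinyl epoxide (acid, zerovalent palladium, soft nucleophiles), the dienyl ether (aqueous acid, amines), the C6 ester (it sits beta to C5, whose hydrogens are vinylogously acidic, so base can expel orsellinate), the tertiary alpha-ketol and the free resorcinol. The stereocentres are not the real difficulty, since each pair can come from one reliable source. The difficulty is the fully substituted C8(=O)–C8a=C4a enone, which must carry C1 on C8a and both C4 and C5 on C4a beside the quaternary C7, together with a late, non-acidic closure of ring B. The key step exploits exactly this enone of ring A with C5 on its beta carbon C4a: that is the pattern left when a C5 radical adds to the beta carbon of a C8 ynone, with C8a emerging as a vinyl iodide ready to receive C1.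

## Logic of the disconnections

**28 ⇒ 27 ⇒ 22 + 25 (via 26).** The acyl C–O bond of the C6 ester is cut first. The aroyl group is the best leaving group in the molecule and the resorcinol is oxidation-prone, so it should be attached last. This separates the flat aromatic part from the chiral core. The forward step must acylate a hindered secondary alcohol beside a free tertiary one with a di-ortho-substituted aroyl electrophile under mild base. The phenol protecting groups must come off with buffered fluoride only, because acid, zerovalent palladium and amines each threaten the vinyl epoxide or the dienyl ether.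

**22 ⇒ 21.** The two O–Si bonds at C6 and C7 are cut. The silyl ethers keep C6–O a poor leaving group through all basic steps. The tertiary C7 oxygen carries TES and not a second TBS group, so that its removal from the sensitive bicycle does not need forcing conditions.

**21 ⇒ 20 ⇒ 19.** The O2–C1 bond is opened (retro oxa-6π) and pivalate is returned to C1 with a hydrogen to C4. Ring B, its dienyl ether and the vinyl epoxide are thereby replaced by a C3 ketone and an allylic pivalate on ring A alone. The forward step must deprotonate C4 selectively, lose pivalate and cyclize under base without acid and without expelling the C6 silyloxy group.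

**19 ⇒ 18 ⇒ 17 ⇒ 16 ⇒ 15.** The C3 ketone is traced to the TES-protected carbinol, the pivalate to the primary alcohol, and the C8a–C1 bond is cut. C1 is a one-carbon unit on the alpha carbon of an enone, which maps onto cross-coupling of an alpha-iodo enone. Keeping C3 as a silyl carbinol until after the coupling avoids acidic C4 hydrogens next to a vinylpalladium species. The coupling must succeed at a tetrasubstituted vinyl iodide.

**15 ⇒ 14 (key).** The C4a–C5 bond of ring A and the C8a–I bond are cut. Ring A becomes an open chain in which C5–C8 come from one chiral piece and C8a–C3 from an alkyne. No stereocentre depends on this step. The forward step needs 6-endo regioselectivity and efficient iodine transfer to the vinyl radical.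

**14 ⇒ 5 + 12 (via 13).** The C8–C8a bond between carbonyl and alkyne is cut, which makes the route convergent. The acetylide must add once to a congested amide carbonyl without touching the primary iodide. The C7 oxygen has to be capped, because a free alpha-hydroxy ynone would close to a furanone.

**5 ⇒ 4 ⇒ 3 ⇒ 1 (via 2).** The C5–I bond goes back to C5–OH, and the amide C–N bond is exchanged for the lactone C–O bond. C5–C8 with both ring A stereocentres then come unchanged from the chiral pool. The two hydroxyls must be differentiated (TBS on the secondary, TES on the tertiary), and the iodide must be in place before the ketone exists so that no lactol can form.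

**12 ⇒ 11 ⇒ 8 + 9 (via 10); 8 ⇒ 7 ⇒ 6.** The C3–C4 bond is cut (propargylation of an epoxy aldehyde), then the two epoxide C–O bonds (asymmetric epoxidation). Both epoxide stereocentres come from one catalytic step, which requires the D-(−)-tartrate series. The C3 carbinol configuration is irrelevant because C3 becomes a ketone.

**25 ⇒ 23 (via 24).** The two aryl O–Si bonds are cut; the acid must be freed from its silyl ester without loss of the aryl silyl ethers.

## Other disconnections considered

**Alternative 1:** Enzymatic dearomatization. Both ring A C–O bonds (C6–O, C7–O) are cut back to an arene, 3-oxoisochromane-7-carboxylic acid A1. In the forward sense a benzoate 1,2-dioxygenase (whole cells, O2) would add two hydroxyls syn to the ipso carbon C7 and the ortho carbon C6, giving the cis-dihydrodiol acid A2 with the C5=C4a–C8a=C8 diene.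
- In its favour: both ring A stereocentres and their cis relationship would come from one catalytic step on a flat bicyclic substrate that already contains C1, C3 and C4. On speed of complexity generation and on avoiding protecting groups at the outset it is better than the chosen plan.
- Against it here: the C7 substituent is a carboxyl that must be reduced to methyl beside a tertiary alcohol on a diene that re-aromatizes easily by dehydration or decarboxylation. The diene must be turned into the C8 ketone with C5 saturated, a net oxidation and transposition with no single reliable step. The lactone carbonyl C3 must still become the enol ether carrying the epoxide. The regiochemistry (C6 versus C8 as the ortho carbon) and the absolute sense of the enzyme on this unnatural substrate cannot be tuned.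
- Comparison: structurally A2 has the right skeleton but the wrong oxidation level at C5, C8, the C7 substituent and C3, whereas the chosen plan carries every carbon at or next to its final oxidation level. Mechanistically, enzyme selectivity is fixed by the protein, while the radical regiochemistry follows from polarity. On step count the alternative starts shorter but is expected to need a longer sequence after its key step, so overall the chosen plan should be no longer.

**Alternative 2:** Enol ether ring-closing metathesis. The C3=C4 bond of ring B is cut to diene A3, which has a vinyl group on C4a and a 1-alkoxyvinyl group carrying the epoxide on O2. A second-generation Grubbs catalyst would close ring B with loss of ethylene to give the tris-TES dienyl ether A4, with C8 as a protected carbinol.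
- In its favour: the fragile dienyl ether and vinyl epoxide would form in one neutral catalytic step with ethylene as the only by-product. On mildness of the ring B closure it is equal to or better than the base-mediated closure chosen here.
- Against it here: the enol ether partner is 1,1-disubstituted and branched by the epoxide, and enol ethers give stabilized, slow ruthenium carbenes; the other partner is part of a conjugated diene. The 1-alkoxyvinyl unit of A3 would need carbonyl methylenation with Cp2TiMe2 next to an epoxide. A4 has two secondary TES ethers (C6, C8) that must later be told apart, and C8 still has to be oxidized.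
- Comparison: the metathesis closes only ring B and leaves the construction of ring A, with vinyl on C4a and CH2O on C8a, unsolved. The chosen key step builds ring A and the C8a handle at once. The C8 redox detour adds steps at the end, so step economy favours the chosen plan.

**Alternative 3:** Alpha-ketol ring expansion. The C6–C7 bond is cut by contracting ring A to the cyclopenta[c]pyran acetyl carbinol A5, in which C8 bears hydroxyl and acetyl. Under Al(OC(CH3)3)3, C6 would migrate from C8 to the acetyl carbon, giving the six-membered ketol A6 with the C8 ketone and the tertiary C7 carbinol.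
- In its favour: the shift is atom-economic and driven by ring enlargement and by conjugation of the new C8 ketone with C4a=C8a. A6 is one desilylation away from 22, so the sequence after the key step would be shorter than in the chosen plan, which is a point for the alternative.
- Against it here: A5 already contains ring B, the dienyl ether and the vinyl epoxide, which must survive a Lewis acidic aluminium alkoxide with heating. The C7 configuration depends on a syn-chelated transition state and on having A5 as a single C8 epimer, itself a quaternary stereocentre to be made. The alkenyl carbon C8a could migrate in place of C6 and give a constitutional isomer, and the reaction is reversible.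
- Comparison: structurally A5 is no simpler than the target in ring count and sensitivity. Mechanistically the chosen plan has no stereo-determining event at C7 (it is taken from the chiral pool), whereas here C7 rests on a rearrangement. Step economy is better after the key step but probably worse before it.

Key step: step 9

Remark on the chemistry: the zinc-mediated propargylation (step 6) is expected to give both C3 carbinol epimers. Because C3 becomes a ketone in step 13 they are carried together, and names and SMILES show the anti epimer for definiteness.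

Remark on the chemistry: a check of the configurations shows that C6, C7 and both epoxide centres of target, lactone 1, key-step precursor 14 and key-step product 15 agree. The CIP label at C6 changes to S in the open-chain iodides 5 and 14 only because CH2I outranks C7; the spatial arrangement is unchanged.

## Route

Step 1
Reactants: 1 2-C-methyl-D-erythrono-1,4-lactone [(3R,4R)-3,4-dihydroxy-3-methyloxolan-2-one]
Product: 3 (3R,4R)-4-(TBS-oxy)-3-methyl-3-(TES-oxy)oxolan-2-one, via mono-TBS lactone 2 (not isolated)
Conditions: TBSCl (1.1 equiv), imidazole, DMF, 0 °C → rt; then TESCl (1.5 equiv), DMAP (cat.), 40 °C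
Reagents that add atoms: tert-butyldimethylsilyl chloride CC(C)(C)[Si](C)(C)Cl; triethylsilyl chloride CC[Si](CC)(CC)Cl
Why: Sequential silylation; TBSCl with imidazole silylates only the secondary hydroxyl, and the smaller TESCl with DMAP then caps the tertiary alpha-hydroxyl, so the two oxygens are differentiated by the reagents themselves and no stereocentre is touched.

Step 2
Reactants: 3 (3R,4R)-4-(TBS-oxy)-3-methyl-3-(TES-oxy)oxolan-2-one
Product: 4 (2R,3R)-3-(TBS-oxy)-4-hydroxy-N-methoxy-N,2-dimethyl-2-(TES-oxy)butanamide
Conditions: MeNHOMe·HCl (3 equiv), AlMe3 (3 equiv), CH2Cl2, 0 °C → rt; aq. potassium sodium tartrate work-up; used at once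
Reagents that add atoms: N,O-dimethylhydroxylamine hydrochloride CNOC.Cl
Why: Weinreb aminolysis of a lactone by the aluminium amide; the quaternary alpha carbon has no hydrogen, so neither epimerization nor beta-elimination is possible, and the aluminium alkoxide of the freed C5 hydroxyl does not promote silyl migration.

Step 3
Reactants: 4 (2R,3R)-3-(TBS-oxy)-4-hydroxy-N-methoxy-N,2-dimethyl-2-(TES-oxy)butanamide
Product: 5 (2R,3S)-3-(TBS-oxy)-4-iodo-N-methoxy-N,2-dimethyl-2-(TES-oxy)butanamide
Conditions: I2, PPh3, imidazole, CH2Cl2, 0 °C → rt
Reagents that add atoms: iodine II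
Why: Appel-type iodination of the primary alcohol through its alkoxyphosphonium salt; it is run immediately and cold so that iodide displacement outpaces relactonization, and the iodide is installed before the C8 ketone exists so that no lactol can interfere.

Step 4
Reactants: 6 (E)-but-2-en-1-ol
Product: 7 [(2R,3R)-3-methyloxiran-2-yl]methanol
Conditions: Ti(OiPr)4 (cat.), D-(−)-diisopropyl tartrate (cat.), t-BuOOH, 4 Å MS, CH2Cl2, −20 °C; non-aqueous work-up
Reagents that add atoms: tert-butyl hydroperoxide CC(C)(C)OO
Why: Sharpless asymmetric epoxidation; the titanium tartrate complex delivers oxygen to one face of the E-allylic alcohol, and the D-(−)-tartrate series sets both epoxide stereocentres as (2R,3R), the trans relationship following from the E alkene.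

Step 5
Reactants: 7 [(2R,3R)-3-methyloxiran-2-yl]methanol
Product: 8 (2S,3R)-3-methyloxirane-2-carbaldehyde
Conditions: (COCl)2, DMSO, CH2Cl2, −78 °C; Et3N, −78 → −20 °C; used as a dried CH2Cl2 solution
Reagents that add atoms: none
Why: Swern oxidation of a primary epoxy alcohol; the volatile aldehyde is not concentrated, and the epoxide C–H is too weakly acidic for epimerization under the short cold amine treatment (the descriptor at C2 changes only through CIP priorities).

Step 6
Reactants: 8 (2S,3R)-3-methyloxirane-2-carbaldehyde; 9 propargyl bromide (3-bromoprop-1-yne)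
Product: 11 (1R)-1-[(2R,3R)-3-methyloxiran-2-yl]but-3-yn-1-ol, via allenylzinc bromide 10 (not isolated)
Conditions: Zn dust, THF/sat. aq. NH4Cl, 0 °C
Reagents that add atoms: none
Why: Barbier propargylation; the allenylzinc species adds to the aldehyde with allylic transposition to give the homopropargylic alcohol and forms the C3–C4 bond; the anti epimer shown is expected to predominate (polar Felkin–Anh addition), and the syn epimer is carried along because this centre is oxidized later.

Step 7
Reactants: 11 (1R)-1-[(2R,3R)-3-methyloxiran-2-yl]but-3-yn-1-ol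
Product: 12 triethyl{[(1R)-1-[(2S,3R)-3-methyloxiran-2-yl]but-3-yn-1-yl]oxy}silane
Conditions: TESCl, imidazole, DMAP (cat.), CH2Cl2, 0 °C
Reagents that add atoms: triethylsilyl chloride CC[Si](CC)(CC)Cl
Why: Silyl ether formation under non-basic conditions that cannot trigger epoxide migration; the secondary TES ether survives the acetylide chemistry and can later be cleaved beside the TBS ether.

Step 8
Reactants: 12 triethyl{[(1R)-1-[(2S,3R)-3-methyloxiran-2-yl]but-3-yn-1-yl]oxy}silane; 5 (2R,3S)-3-(TBS-oxy)-4-iodo-N-methoxy-N,2-dimethyl-2-(TES-oxy)butanamide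
Product: 14 (2S,3R,8R)-2-(TBS-oxy)-1-iodo-3-methyl-8-[(2S,3R)-3-methyloxiran-2-yl]-3,8-bis(TES-oxy)oct-5-yn-4-one, via lithium acetylide 13 (not isolated)
Conditions: 12 (1.3 equiv), n-BuLi (1.2 equiv), THF, −78 °C; then 5, −78 → −40 °C; AcOH quench at −78 °C
Reagents that add atoms: none
Why: Acetylide addition to a Weinreb amide; the chelated tetrahedral intermediate stops the reaction at the ketone stage, the alkyne is kept in excess over n-BuLi so that no butyllithium remains to exchange the iodide, and the cold acidic quench prevents the intermediate alkoxide from displacing the C5 iodide.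

Step 9
Reactants: 14 (2S,3R,8R)-2-(TBS-oxy)-1-iodo-3-methyl-8-[(2S,3R)-3-methyloxiran-2-yl]-3,8-bis(TES-oxy)oct-5-yn-4-one
Product: 15 (5R,6R)-5-(TBS-oxy)-2-iodo-6-methyl-3-{(2R)-2-[(2S,3R)-3-methyloxiran-2-yl]-2-(TES-oxy)ethyl}-6-(TES-oxy)cyclohex-2-en-1-one
Conditions: (Bu3Sn)2 (0.1 equiv), hν (sunlamp, Pyrex), benzene (0.05 M), 60–80 °C
Reagents that add atoms: none
Why: Photolysis of (Bu3Sn)2 gives Bu3Sn radicals that abstract iodine from C5 of 14; the nucleophilic primary C5 radical adds to C4a, the electron-poor beta carbon of the ynone, forming the C4a–C5 bond, and the resulting C8a vinyl radical abstracts iodine from a second molecule of 14, which creates the C8a–I bond and carries the chain. The closest known reaction type is the iodine atom-transfer radical cyclization of iodoalkyl alkynes, together with the radical addition of alkyl iodides to ynoates that places the alkyl group on the beta carbon and iodine on the alpha carbon. Ring A closes in the 6-endo-dig mode; 5-exo-dig closure at C8a is disfavoured because it is polarity-mismatched, would give an unstabilized vinyl radical and must accommodate the sp2 carbon C8 in a five-membered transition state. No stereocentre is formed, and C6, C7 and the epoxide centres are not involved. The selectivity needed is therefore regiochemical and is secured by the polarization of the ynone. The quaternary C7 leaves the ketone without an enolizable alpha position, and a radical at C5, unlike an organometallic, does not expel the C6 silyloxy group. The ditin/light protocol is preferred to a trialkylborane initiator, whose ethyl radicals and boron centre could add to the ynone in a conjugate sense, and moderate concentration favours iodine transfer over hydrogen abstraction by the vinyl radical.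

Step 10
Reactants: 15 (5R,6R)-5-(TBS-oxy)-2-iodo-6-methyl-3-{(2R)-2-[(2S,3R)-3-methyloxiran-2-yl]-2-(TES-oxy)ethyl}-6-(TES-oxy)cyclohex-2-en-1-one
Product: 16 (5R,6R)-5-(TBS-oxy)-2-(hydroxymethyl)-6-methyl-3-{(2R)-2-[(2S,3R)-3-methyloxiran-2-yl]-2-(TES-oxy)ethyl}-6-(TES-oxy)cyclohex-2-en-1-one
Conditions: Bu3SnCH2OH (2 equiv), Pd2(dba)3 (5 mol %), AsPh3 (20 mol %), CuI (10 mol %), NMP, 50 °C
Reagents that add atoms: (tributylstannyl)methanol CCCC[Sn](CCCC)(CCCC)CO
Why: Stille cross-coupling of an alpha-iodo enone; zerovalent palladium inserts into the activated C8a–I bond, the weakly bound arsine and CuI speed transmetallation of the hydroxymethyl group, and reductive elimination forms C8a–C1; the epoxide is not allylic at this stage and is inert to the catalyst.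

Step 11
Reactants: 16 (5R,6R)-5-(TBS-oxy)-2-(hydroxymethyl)-6-methyl-3-{(2R)-2-[(2S,3R)-3-methyloxiran-2-yl]-2-(TES-oxy)ethyl}-6-(TES-oxy)cyclohex-2-en-1-one
Product: 17 [(4R,5R)-4-(TBS-oxy)-5-methyl-2-{(2R)-2-[(2S,3R)-3-methyloxiran-2-yl]-2-(TES-oxy)ethyl}-6-oxo-5-(TES-oxy)cyclohex-1-en-1-yl]methyl pivalate
Conditions: PivCl, pyridine, DMAP (cat.), CH2Cl2, 0 °C
Reagents that add atoms: pivaloyl chloride CC(C)(C)C(=O)Cl
Why: Acylation of the only free hydroxyl; the pivalate protects C1–O through the next two steps and later serves as the leaving group for ring B formation.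

Step 12
Reactants: 17 [(4R,5R)-4-(TBS-oxy)-5-methyl-2-{(2R)-2-[(2S,3R)-3-methyloxiran-2-yl]-2-(TES-oxy)ethyl}-6-oxo-5-(TES-oxy)cyclohex-1-en-1-yl]methyl pivalate
Product: 18 [(4R,5R)-4-(TBS-oxy)-2-{(2R)-2-hydroxy-2-[(2R,3R)-3-methyloxiran-2-yl]ethyl}-5-methyl-6-oxo-5-(TES-oxy)cyclohex-1-en-1-yl]methyl pivalate
Conditions: PPTS (0.2 equiv), MeOH/CH2Cl2 (1:1), 0 °C
Reagents that add atoms: none
Why: Mild acid methanolysis cleaves the secondary TES ether much faster than the secondary TBS or the hindered tertiary TES ether and leaves the epoxide intact at 0 °C; any loss of the C7 TES group is harmless, since that material converges on 22 in step 15.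

Step 13
Reactants: 18 [(4R,5R)-4-(TBS-oxy)-2-{(2R)-2-hydroxy-2-[(2R,3R)-3-methyloxiran-2-yl]ethyl}-5-methyl-6-oxo-5-(TES-oxy)cyclohex-1-en-1-yl]methyl pivalate
Product: 19 [(4R,5R)-4-(TBS-oxy)-5-methyl-2-{2-[(2S,3R)-3-methyloxiran-2-yl]-2-oxoethyl}-6-oxo-5-(TES-oxy)cyclohex-1-en-1-yl]methyl pivalate
Conditions: Dess–Martin periodinane, pyridine, CH2Cl2, 0 °C → rt; crude product used directly
Reagents that add atoms: none
Why: Buffered periodinane oxidation of a secondary alcohol to the epoxy ketone under nearly neutral conditions; it removes the C3 stereocentre, so both carbinol epimers converge here.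

Step 14
Reactants: 19 [(4R,5R)-4-(TBS-oxy)-5-methyl-2-{2-[(2S,3R)-3-methyloxiran-2-yl]-2-oxoethyl}-6-oxo-5-(TES-oxy)cyclohex-1-en-1-yl]methyl pivalate
Product: 21 (6R,7R)-6-(TBS-oxy)-7-methyl-3-[(2S,3R)-3-methyloxiran-2-yl]-7-(TES-oxy)-6,7-dihydro-1H-isochromen-8(5H)-one, via oxatriene 20 (not isolated)
Conditions: DBU (1.5 equiv), CH2Cl2 (0.01 M), 0 °C → rt
Reagents that add atoms: none
Why: DBU removes a C4 hydrogen (alpha to the C3 ketone and vinylogous to the C8 ketone), vinylogous E1cB loss of pivalate gives the 1-oxatriene 20, and thermal oxa-6π electrocyclization forms the O2–C1 bond; the 2H-pyran is favoured because it restores the C4a=C8a–C8=O conjugation as a vinylogous ester, direct O-alkylation of the dienolate at C1 would give the same product, and the silyloxy group at C6 is too poor a leaving group to compete.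

Step 15
Reactants: 21 (6R,7R)-6-(TBS-oxy)-7-methyl-3-[(2S,3R)-3-methyloxiran-2-yl]-7-(TES-oxy)-6,7-dihydro-1H-isochromen-8(5H)-one
Product: 22 (6R,7R)-6,7-dihydroxy-7-methyl-3-[(2S,3R)-3-methyloxiran-2-yl]-6,7-dihydro-1H-isochromen-8(5H)-one
Conditions: HF·pyridine, excess pyridine, THF, 0 °C → rt
Reagents that add atoms: none
Why: Fluoride-driven desilylation buffered by pyridine; the tertiary TES ether is cleaved readily and the secondary TBS ether more slowly, while the buffered medium is weakly acidic enough to spare the vinyl epoxide and the dienyl ether.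

Step 16
Reactants: 23 orsellinic acid (2,4-dihydroxy-6-methylbenzoic acid)
Product: 25 2,4-bis(TBS-oxy)-6-methylbenzoic acid, via tris-silyl orsellinate 24 (not isolated)
Conditions: TBSCl (3.5 equiv), imidazole, DMF, rt; then AcOH/THF/H2O, rt
Reagents that add atoms: tert-butyldimethylsilyl chloride CC(C)(C)[Si](C)(C)Cl
Why: Exhaustive silylation followed by selective hydrolysis of the silyl ester, which is far more labile to aqueous acid than aryl silyl ethers; everything is done at room temperature to avoid decarboxylation.

Step 17
Reactants: 25 2,4-bis(TBS-oxy)-6-methylbenzoic acid; 22 (6R,7R)-6,7-dihydroxy-7-methyl-3-[(2S,3R)-3-methyloxiran-2-yl]-6,7-dihydro-1H-isochromen-8(5H)-one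
Product: 27 (6R,7R)-7-hydroxy-7-methyl-3-[(2S,3R)-3-methyloxiran-2-yl]-8-oxo-5,6,7,8-tetrahydro-1H-isochromen-6-yl 2,4-bis(TBS-oxy)-6-methylbenzoate, via acid chloride 26 (not isolated)
Conditions: 25 (1.5 equiv), 1-chloro-N,N,2-trimethylprop-1-en-1-amine, CH2Cl2, 0 °C → rt; then 22, Et3N, DMAP, CH2Cl2, 0 °C → rt
Reagents that add atoms: none
Why: Neutral acid chloride formation that leaves the aryl silyl ethers intact, then DMAP-assisted acylation; the electron-rich aroyl chloride reacts with acylium character, which offsets its ortho substituents, and only the secondary C6 hydroxyl is acylated because the tertiary C7 hydroxyl is too hindered, with C6 retaining its configuration.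

Step 18
Reactants: 27 (6R,7R)-7-hydroxy-7-methyl-3-[(2S,3R)-3-methyloxiran-2-yl]-8-oxo-5,6,7,8-tetrahydro-1H-isochromen-6-yl 2,4-bis(TBS-oxy)-6-methylbenzoate
Product: 28 (6R,7R)-7-hydroxy-7-methyl-3-[(2S,3R)-3-methyloxiran-2-yl]-8-oxo-5,6,7,8-tetrahydro-1H-isochromen-6-yl 2,4-dihydroxy-6-methylbenzoate (target)
Conditions: TBAF (2.2 equiv), AcOH (2.5 equiv), THF, 0 °C
Reagents that add atoms: none
Why: Aryl silyl ethers are cleaved rapidly by fluoride, and the acetic acid buffer protonates the phenoxides at once so that the medium never becomes basic enough to eliminate the C6 ester through C5 or to open the vinyl epoxide.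

## Compound list

1 | 2-C-methyl-D-erythrono-1,4-lactone | O[C@@H]1COC(=O)[C@]1(C)O | starting material
2 | (3R,4R)-4-(TBS-oxy)-3-hydroxy-3-methyloxolan-2-one | CC(C)(C)[Si](C)(C)O[C@@H]1COC(=O)[C@]1(C)O | intermediate (not isolated)
3 | (3R,4R)-4-(TBS-oxy)-3-methyl-3-(TES-oxy)oxolan-2-one | CC(C)(C)[Si](C)(C)O[C@@H]1COC(=O)[C@]1(C)O[Si](CC)(CC)CC | intermediate
4 | (2R,3R)-3-(TBS-oxy)-4-hydroxy-N-methoxy-N,2-dimethyl-2-(TES-oxy)butanamide | CON(C)C(=O)[C@](C)(O[Si](CC)(CC)CC)[C@@H](CO)O[Si](C)(C)C(C)(C)C | intermediate
5 | (2R,3S)-3-(TBS-oxy)-4-iodo-N-methoxy-N,2-dimethyl-2-(TES-oxy)butanamide | CON(C)C(=O)[C@](C)(O[Si](CC)(CC)CC)[C@@H](CI)O[Si](C)(C)C(C)(C)C | intermediate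
6 | (E)-but-2-en-1-ol | C/C=C/CO | starting material
7 | [(2R,3R)-3-methyloxiran-2-yl]methanol | OC[C@H]1O[C@@H]1C | intermediate
8 | (2S,3R)-3-methyloxirane-2-carbaldehyde | O=C[C@H]1O[C@@H]1C | intermediate
9 | propargyl bromide | C#CCBr | starting material
10 | allenylzinc bromide | C=C=C[Zn]Br | intermediate (not isolated)
11 | (1R)-1-[(2R,3R)-3-methyloxiran-2-yl]but-3-yn-1-ol | C#CC[C@@H](O)[C@H]1O[C@@H]1C | intermediate
12 | triethyl{[(1R)-1-[(2S,3R)-3-methyloxiran-2-yl]but-3-yn-1-yl]oxy}silane | C#CC[C@@H](O[Si](CC)(CC)CC)[C@H]1O[C@@H]1C | intermediate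
13 | lithium acetylide of 12 | [Li]C#CC[C@@H](O[Si](CC)(CC)CC)[C@H]1O[C@@H]1C | intermediate (not isolated)
14 | iodo ynone, key-step precursor | CC(C)(C)[Si](C)(C)O[C@H](CI)[C@@](C)(O[Si](CC)(CC)CC)C(=O)C#CC[C@@H](O[Si](CC)(CC)CC)[C@H]1O[C@@H]1C | intermediate
15 | ring A alpha-iodo enone, key-step product | CC(C)(C)[Si](C)(C)O[C@@H]1CC(C[C@@H](O[Si](CC)(CC)CC)[C@H]2O[C@@H]2C)=C(I)C(=O)[C@]1(C)O[Si](CC)(CC)CC | intermediate
16 | 2-(hydroxymethyl) enone | CC(C)(C)[Si](C)(C)O[C@@H]1CC(C[C@@H](O[Si](CC)(CC)CC)[C@H]2O[C@@H]2C)=C(CO)C(=O)[C@]1(C)O[Si](CC)(CC)CC | intermediate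
17 | allylic pivalate | CC(C)(C)[Si](C)(C)O[C@@H]1CC(C[C@@H](O[Si](CC)(CC)CC)[C@H]2O[C@@H]2C)=C(COC(=O)C(C)(C)C)C(=O)[C@]1(C)O[Si](CC)(CC)CC | intermediate
18 | C3 alcohol pivalate | CC(C)(C)[Si](C)(C)O[C@@H]1CC(C[C@@H](O)[C@H]2O[C@@H]2C)=C(COC(=O)C(C)(C)C)C(=O)[C@]1(C)O[Si](CC)(CC)CC | intermediate
19 | C3 ketone pivalate | CC(C)(C)[Si](C)(C)O[C@@H]1CC(CC(=O)[C@H]2O[C@@H]2C)=C(COC(=O)C(C)(C)C)C(=O)[C@]1(C)O[Si](CC)(CC)CC | intermediate
20 | (Z)-1-oxatriene (2-methylidene dienone) | CC(C)(C)[Si](C)(C)O[C@@H]1C/C(=C/C(=O)[C@H]2O[C@@H]2C)C(=C)C(=O)[C@]1(C)O[Si](CC)(CC)CC | intermediate (not isolated)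
21 | (6R,7R)-6-(TBS-oxy)-7-methyl-3-[(2S,3R)-3-methyloxiran-2-yl]-7-(TES-oxy)-6,7-dihydro-1H-isochromen-8(5H)-one | CC(C)(C)[Si](C)(C)O[C@@H]1CC2=C(COC([C@H]3O[C@@H]3C)=C2)C(=O)[C@]1(C)O[Si](CC)(CC)CC | intermediate
22 | (6R,7R)-6,7-dihydroxy-7-methyl-3-[(2S,3R)-3-methyloxiran-2-yl]-6,7-dihydro-1H-isochromen-8(5H)-one | O[C@@H]1CC2=C(COC([C@H]3O[C@@H]3C)=C2)C(=O)[C@]1(C)O | intermediate
23 | orsellinic acid | Cc1cc(O)cc(O)c1C(=O)O | starting material
24 | TBS 2,4-bis(TBS-oxy)-6-methylbenzoate | Cc1cc(O[Si](C)(C)C(C)(C)C)cc(O[Si](C)(C)C(C)(C)C)c1C(=O)O[Si](C)(C)C(C)(C)C | intermediate (not isolated)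
25 | 2,4-bis(TBS-oxy)-6-methylbenzoic acid | Cc1cc(O[Si](C)(C)C(C)(C)C)cc(O[Si](C)(C)C(C)(C)C)c1C(=O)O | intermediate
26 | 2,4-bis(TBS-oxy)-6-methylbenzoyl chloride | Cc1cc(O[Si](C)(C)C(C)(C)C)cc(O[Si](C)(C)C(C)(C)C)c1C(=O)Cl | intermediate (not isolated)
27 | bis-TBS-protected orsellinate ester | Cc1cc(O[Si](C)(C)C(C)(C)C)cc(O[Si](C)(C)C(C)(C)C)c1C(=O)O[C@@H]1CC2=C(COC([C@H]3O[C@@H]3C)=C2)C(=O)[C@]1(C)O | intermediate
28 | CNP0323247.1 | Cc1cc(O)cc(O)c1C(=O)O[C@@H]1CC2=C(COC([C@H]3O[C@@H]3C)=C2)C(=O)[C@]1(C)O | target

## Step count and risk

Total step count: 18. Longest linear sequence: 14 steps (steps 4–15, 17 and 18, from 6).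

Least certain steps:

**Step 9 (key step).** Iodine transfer to the carbonyl-conjugated C8a vinyl radical may be too slow. Hydrogen abstraction from the medium or a 1,5-hydrogen shift from the side chain could then interrupt the chain, and light could degrade the iodo enone as it forms. Closure in the 5-exo sense is the second concern. Fallback: 14 is cyclized reductively with Bu3SnH (slow addition, AIBN, benzene, 80 °C), where hydrogen transfer from tin traps the vinyl radical regardless of its reactivity toward iodides, to give the iodine-free ring A enone F1. Alpha-iodination of F1 (I2, pyridine, DMAP, CH2Cl2) then returns to 15. The regiochemistry is intrinsic to the ynone and is the same in both variants.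

**Step 8.** Addition to the congested amide carbonyl may be slow. On warming, the tetrahedral alkoxide could displace the C5 iodide intramolecularly, or traces of butyllithium could exchange it. Fallback: 5 is reduced (i-Bu2AlH, CH2Cl2, −78 °C) to the alpha-silyloxy aldehyde F2, which has no alpha hydrogen. Zinc-mediated alkynylation with 12 (Zn(OTf)2, Et3N, toluene, rt) gives the propargylic alcohol F3 as a carbinol mixture through a non-nucleophilic zinc alkoxide. Dess–Martin oxidation then returns to 14.

**Step 10.** Transfer of the sp3 hydroxymethyl group to a tetrasubstituted vinylpalladium species may be slow, so that protodeiodination, butyl transfer or homocoupling take over. Fallback: 15 undergoes methoxycarbonylation (Pd(OAc)2, PPh3, CO 1 atm, MeOH, Et3N, DMF, 60 °C), an insertion that is little affected by crowding, to the methyl ester F4. Reduction with i-Bu2AlH (−78 °C) gives the C1,C8 diol F5, selective pivaloylation of the primary hydroxyl gives F6, and PPTS/MeOH gives the C3,C8 diol F7. Dess–Martin oxidation of both carbinols returns to 19, one step longer than the main line.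

**Step 14.** The exposed 2-methylidene dienone 20 may undergo intermolecular conjugate addition or oligomerize before it cyclizes, or base may attack C5 and expel the C6 silyloxy group. Fallback: ring B is closed through the other C–O bond. From 15, PPTS/MeOH gives the iodo enone carbinol F8 and Dess–Martin oxidation gives the iodo enone ketone F9. Stille coupling with Bu3SnCH2OH then gives a hydroxy ketone that closes to the lactol F10. Dehydration of the lactol (MsCl, Et3N, CH2Cl2, −20 → 0 °C) returns to 21. This order is not the first choice because the coupling then runs beside acidic C4 hydrogens.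

**Step 15.** During the slow cleavage of the secondary TBS ether, HF may open the vinyl epoxide or hydrate the dienyl ether. Fallback: the silyl groups are removed before ring B exists. HF·pyridine on 19 gives the diol diketone pivalate F11, and DBU (as in step 14) then gives 22 directly.

## Further compounds

F1 | step 9 | (5R,6R)-5-(TBS-oxy)-6-methyl-3-{(2R)-2-[(2S,3R)-3-methyloxiran-2-yl]-2-(TES-oxy)ethyl}-6-(TES-oxy)cyclohex-2-en-1-one | CC(C)(C)[Si](C)(C)O[C@@H]1CC(C[C@@H](O[Si](CC)(CC)CC)[C@H]2O[C@@H]2C)=CC(=O)[C@]1(C)O[Si](CC)(CC)CC
F2 | step 8 | (2R,3S)-3-(TBS-oxy)-4-iodo-2-methyl-2-(TES-oxy)butanal | O=C[C@](C)(O[Si](CC)(CC)CC)[C@@H](CI)O[Si](C)(C)C(C)(C)C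
F3 | step 8 | propargylic alcohol corresponding to 14, C8 carbinol as epimer mixture | OC(C#CC[C@@H](O[Si](CC)(CC)CC)[C@H]1O[C@@H]1C)[C@](C)(O[Si](CC)(CC)CC)[C@@H](CI)O[Si](C)(C)C(C)(C)C
F4 | step 10 | methyl ester at C8a of the ring A enone | CC(C)(C)[Si](C)(C)O[C@@H]1CC(C[C@@H](O[Si](CC)(CC)CC)[C@H]2O[C@@H]2C)=C(C(=O)OC)C(=O)[C@]1(C)O[Si](CC)(CC)CC
F5 | step 10 | C1,C8 diol, C8 carbinol as epimer mixture | CC(C)(C)[Si](C)(C)O[C@@H]1CC(C[C@@H](O[Si](CC)(CC)CC)[C@H]2O[C@@H]2C)=C(CO)C(O)[C@]1(C)O[Si](CC)(CC)CC
F6 | step 10 | C1 pivalate of F5 | CC(C)(C)[Si](C)(C)O[C@@H]1CC(C[C@@H](O[Si](CC)(CC)CC)[C@H]2O[C@@H]2C)=C(COC(=O)C(C)(C)C)C(O)[C@]1(C)O[Si](CC)(CC)CC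
F7 | step 10 | C3,C8 diol C1 pivalate | CC(C)(C)[Si](C)(C)O[C@@H]1CC(C[C@@H](O)[C@H]2O[C@@H]2C)=C(COC(=O)C(C)(C)C)C(O)[C@]1(C)O[Si](CC)(CC)CC
F8 | step 14 | alpha-iodo enone with free C3 carbinol | CC(C)(C)[Si](C)(C)O[C@@H]1CC(C[C@@H](O)[C@H]2O[C@@H]2C)=C(I)C(=O)[C@]1(C)O[Si](CC)(CC)CC
F9 | step 14 | alpha-iodo enone with C3 ketone | CC(C)(C)[Si](C)(C)O[C@@H]1CC(CC(=O)[C@H]2O[C@@H]2C)=C(I)C(=O)[C@]1(C)O[Si](CC)(CC)CC
F10 | step 14 | ring B lactol (C3 hemiketal, epimer mixture at C3) | CC(C)(C)[Si](C)(C)O[C@@H]1CC2=C(COC(O)([C@H]3O[C@@H]3C)C2)C(=O)[C@]1(C)O[Si](CC)(CC)CC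
F11 | step 15 | desilylated diol diketone pivalate | O[C@@H]1CC(CC(=O)[C@H]2O[C@@H]2C)=C(COC(=O)C(C)(C)C)C(=O)[C@]1(C)O
A1 | alternative 1 | 3-oxoisochromane-7-carboxylic acid | O=C1Cc2ccc(C(=O)O)cc2CO1
A2 | alternative 1 | cis-dihydrodiol acid of the isochromanone | O[C@@H]1C=C2CC(=O)OCC2=C[C@@]1(O)C(=O)O
A3 | alternative 2 | metathesis precursor with C4a vinyl and 1-alkoxyvinyl groups, tris-TES ether | CC[Si](CC)(CC)O[C@@H]1CC(C=C)=C(COC(=C)[C@H]2O[C@@H]2C)[C@H](O[Si](CC)(CC)CC)[C@]1(C)O[Si](CC)(CC)CC
A4 | alternative 2 | bicyclic dienyl ether, tris-TES ether | CC[Si](CC)(CC)O[C@@H]1CC2=C(COC([C@H]3O[C@@H]3C)=C2)[C@H](O[Si](CC)(CC)CC)[C@]1(C)O[Si](CC)(CC)CC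
A5 | alternative 3 | cyclopenta[c]pyran acetyl carbinol, C6 TBS ether | CC(=O)[C@@]1(O)[C@H](O[Si](C)(C)C(C)(C)C)CC2=C1COC([C@H]3O[C@@H]3C)=C2
A6 | alternative 3 | C6-silylated bicyclic ketol core | CC(C)(C)[Si](C)(C)O[C@@H]1CC2=C(COC([C@H]3O[C@@H]3C)=C2)C(=O)[C@]1(C)O
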